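The earlier runs and the new flask were generated by integration on assumed constants, noise included.

The target in each flask stands between a rate of making and a rate of losing, and the two earlier runs give a reading of each.

| setting | beta | eta | south-west | north-west | east | north-east |
|---|---|---|---|---|---|---|
| starting material | 0.0084 M | 0.099 M | 0.015 M | 0.030 M | 0.060 M | 0.12 M |
| gas phase | 18 mM (held) | 18 mM (held) | 18 mM (held) | 18 mM (held) | 18 mM (held) | 18 mM (held) |
| remark | run made earlier | run made earlier |  |  |  |  |
| time |  |  | 10 min | 10 min | 10 min | 10 min |

| run | time / min | target / % |
|---|---|---|
| beta | 1.33 | 28.4 |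
| beta | 2.50 | 50.6 |
| beta | 4.00 | 64.9 |
| beta | 5.00 | 71.3 |
| beta | 6.00 | 72.9 |
| beta | 8.00 | 76.2 |
| eta | 0.500 | 1.3 |
| eta | 1.00 | 2.9 |
| eta | 1.50 | 7.1 |
| eta | 2.50 | 10.7 |
| eta | 4.00 | 13.2 |
| eta | 8.00 | 22.3 |

(each reading ± 1 percentage point)

- [target] at the end for south-west, north-west, east, north-east, in this order
- how that number moves from the first to the last of them (rises, then falls / hardly changes / rises all the way / falls all the way / falls, then rises)

- at the start none of the gas phase is in solution
- "hardly changes" means that all values lie within two and a half points (for a concentration: within two and a half percent of the largest)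

Eta holds 11.8 times the charge of beta, yet its early rise, S = 0.00424 M min⁻¹ against 0.00179 M min⁻¹ in beta, is 2.37 times as fast, so at high charge the crossing of the gas phase into solution is taken as the rate-limiting step, and a charge c needs a fill time c/S. Later eta climbs at 0.00209 M min⁻¹, slower than S, and this gap, set against a mean target of 0.0163 M, reads as a target life of 7.60 min in eta. Beta is still rising at 76.2% of its charge, so that life is taken to lengthen in inverse proportion to the charge.

Fill time and life are then equal at the crossover charge c†, 0.0565 M. Above c† the target rises first-order towards S times its life, which gives 0.0292 M for east and 0.0212 M for north-east, so this reckoning expects the row to turn downward.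

The forecast gave 0.0102 M, 0.017 M, 0.0235 M and 0.027 M, so rises all the way: “The target keeps rising with charge, though with diminishing returns”.

The flasks gave 0.0110 M, 0.0192 M, 0.0271 M and 0.0251 M, so rises, then falls, turning at 0.075 M.

    target → over-reaction product (k = 2.10 × 10⁻⁵ min⁻¹)
    gas phase ⇌ dissolved gas, rate k2*(csat - [dissolved gas]) (kL = 0.270 min⁻¹)
    starting material + dissolved gas ⇌ target (K = 270 M⁻¹, k = 190 M⁻¹ min⁻¹)
    starting material + target → side product (k = 1.60 M⁻¹ min⁻¹)

South-west, charged below c†, has a fill time of 3.54 min, and its target has a half-life of 62 min against starting material at 3.24 min, long against 10 min, and it ends with target at 73.2% and starting material at 18.5% of its charge. North-east, charged above c†, has a fill time of 28.3 min, longer than the run, and ends with target at 20.9%, starting material at 47.6% and side product, which counts double, at 31.6%.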